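## Structural features

The target is a 5/6/11 tricyclic diterpenoid monoacetate. Ring A (cyclopentane C11–C15) is cis-fused to ring B (cyclohexene C9, C10, C11, C15, C16, C17) along C11–C15. The eleven-membered ring C (C2–C12) shares C11–C12 with ring A and the C9=C10–C11 unit with ring B, so rings B and C form a bridged bicyclo[8.3.1] system whose one-carbon bridge C10 carries the tetrasubstituted alkene C9=C10.

Five contiguous stereocentres run C17–C16–C15–C11–C12: quaternary C15 with its methyl, C11–H cis to that methyl, the C12–C2 bond on the same face, and a trans-diol (C16–OH on the opposite face, C17–OH on the methyl face). C6 (methyl) and C3 (acetoxy) lie remote in ring C. In CIP terms the target is 3R,6S,11R,12R,15R,16R,17R.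

The fragile groups are the secondary allylic acetate at C3 next to the exocyclic methylene C1=C2, the allylic C17 hydroxyl (which can ionise or eliminate), and the two hindered alkenes, which forbid late hydrogenation and strong acid. The real difficulty is threefold: closing medium ring C, placing the fully substituted C9=C10 alkene regioselectively beside the oxygenated C16/C17 pair, and holding C11, C12 and C15 in the cis-hydrindane arrangement.

The key step exploits the fact that rings A and B with the C15 and C10 methyls map atom for atom onto the annulation product of 2-methylcyclopentane-1,3-dione (C11–C15, with carbonyl carbons C11 and C14 flanking C15) and ethyl vinyl ketone (C16, C17, C9, C10 and the C10 methyl). Quaternary C15 is then a prochiral centre between two enantiotopic carbonyls. One amino-acid-catalysed aldol closure of C10 onto C11 builds ring B and fixes the absolute configuration, from which every other ring stereocentre is relayed.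

## Logic of the disconnections

**37 ⇒ 36 ⇒ 35.** Only heteroatom bonds are cut: the two O–Si bonds at C16/C17 and the O–acyl bond at C3. This postpones the free trans-diol and the allylic acetate to the end. The forward steps must acylate a single free hydroxyl and remove silicon without touching the ester.

**35 ⇒ 34.** The C2–C3 bond of ring C is cut. The C1=C2–C3(OH) unit is exactly what an alkenyl-metal addition to an aldehyde delivers, so this cut removes the eleven-membered ring and the C3 stereocentre together and leaves an acyclic chain on a rigid A/B core. The forward closure must beat oligomerisation and must favour the 3R face.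

**34 ⇒ 32 ⇒ 30 ⇒ 29.** Functional-group changes only: the C3 aldehyde comes from cleaving the terminal trisubstituted alkene, and the C2 triflate comes from a methyl ketone that in turn comes from a vinyl group. Both reactive ends of the macrocyclisation are thereby stored as alkenes of different substitution. The forward steps must discriminate between mono-, tri- and tetrasubstituted alkenes.

**29 ⇒ 28 ⇒ 27 ⇒ 26 ⇒ 25 ⇒ 24.** The C12–C2 bond is cut and a carbonyl is restored at C14 as the activating group for a conjugate addition. The C12 stereocentre is then derived from C11. The forward addition must enter trans to C10, and the C14 carbonyl must afterwards be removed under conditions that spare silyl ethers and alkenes.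

**24 ⇒ 23 ⇒ 22 ⇒ 21 ⇒ 18 + 20 (from 19).** The C8–C9 bond is cut between an sp2 carbon and an sp3 carbon. This splits off the whole C3–C8 chain with its C6 stereocentre as a chiral-pool diene and reduces the problem to the bicyclic core. The forward coupling must engage a hindered tetrasubstituted alkenyl triflate, and the C14 oxygen must be carried masked until the coupling is done.

**18 ⇒ 17 ⇒ 16 ⇒ 15 ⇒ 14 ⇒ 13 ⇒ 12.** The C9–O triflate bond, the C17–O bond and the C10–H/C11–H bonds are all traced back to one carbonyl at C9. This puts three tasks on one functional group. The forward steps need cis-selective hydrogenation and two enolisations of opposite regiochemistry.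

**12 ⇒ 11 ⇒ 10 ⇒ 9 ⇒ 8 ⇒ 7.** The C16–O bond is cut back to the C16=C17 enone, and that alkene back to the saturated α′ position. The C16 stereocentre is then controlled by the neighbouring quaternary C15. The forward step must attack the less substituted of two enone β-carbons, on the face opposite the C15 methyl.

**7 ⇒ 6 ⇒ 5.** The C14 carbonyl is masked as a silyl-protected carbinol so that every enolate on the way to 18 forms at C9 only. The forward reduction must distinguish the saturated ketone from the enone.

**5 ⇒ 4 ⇒ 3.** The C10=C11 bond is cut (aldol condensation). This removes ring B and the only stereocentre of 5 and reveals a symmetric triketone. The forward step must discriminate the enantiotopic carbonyls C11 and C14.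

**3 ⇒ 1 + 2.** The C15–C16 bond is cut (Michael addition), which leads to two commodity chemicals. The forward step needs only monoalkylation at carbon.

## Other disconnections considered

**Alternative 1: anionic oxy-Cope ring expansion.**
- **Cut:** C11–C12 is broken and C3–C9 is made in the retrosynthetic sense. Ring C contracts to a cycloheptanol that is spiro-fused at C9 to ring B and carries a buta-1,3-dienyl group on the carbinol carbon C3 (A2).
- **Forward key step:** KH with 18-crown-6 gives the potassium alkoxide of A2. The [3,3] shift of the C12=C2–C3–C9–C10=C11 array forms C11–C12, cleaves C3–C9 and moves the ring-B alkene to C9=C10. Me3SiCl traps the enolate (oxygen on C3, nucleophilic carbon C2) as silyl enol ether A1.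
- **In its favour:** ring C arises without high dilution. C9=C10 is formed regiospecifically, which is better than the chosen plan, where this rests on a selective enolisation. C11 and C12 are set in one concerted event, and the C2/C3 enol ether is ready for methylenation at C2.
- **Against it here:** quaternary C9 and tertiary C3 must be built with defined relative configuration. A chair-like transition state with an (E)-dienyl unit would place C13 equatorial and lead to the C12 epimer, so a (Z)-alkene or a boat is required. C15 must be made without the aldol. Ring A must still be closed from the two vinyl groups, and the resulting C13=C14 alkene must be reduced in the presence of C9=C10.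
- **Comparison:** the rearrangement achieves more per step than any single step of the chosen plan. Both plans set C3 late by a carbonyl addition or reduction and are equal on that point. Overall length is expected to be similar, because the precursor assembly and the ring-A endgame are long.

**Alternative 2: transannular ring-closing metathesis.**
- **Cut:** the C9=C10 alkene. The precursor A4 is a thirteen-membered ring (C9, C8–C2, C12, C11, C15, C16, C17) fused to ring A, with an exocyclic methylene on C9 and an isopropenyl group on C11.
- **Forward key step:** the second-generation Hoveyda–Grubbs catalyst joins the two 1,1-disubstituted alkenes across the ring, expels ethylene and closes rings B and C at once to give the target acetonide A3.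
- **In its favour:** every stereocentre is in place before the key step and only an acetal hydrolysis follows. This endgame is shorter and uses fewer protecting groups than the chosen plan, and it avoids the enolisation problem at C9.
- **Against it here:** a tetrasubstituted alkene from two 1,1-disubstituted alkenes is the most demanding metathesis class. The C1=C2 methylene is a third competent alkene. The trans-fused acetonide adds strain. A thirteen-membered ring must still be made first, so a macrocyclisation is not avoided (equal to the chosen plan).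
- **Comparison:** A3 is better on convergence. The chosen plan is better on the reliability of the bond that makes C9=C10 (alkenyl triflate coupling) and on how cheaply rings A and B are reached.

**Alternative 3: alkenylchromium closure of ring B.**
- **Cut:** the C9–C17 bond. The precursor A6 is the A/C bicycle with a C9 enol triflate and a C17 aldehyde.
- **Forward key step:** CrCl2 with catalytic NiCl2 turns the triflate into an alkenylchromium species that adds to the aldehyde, closing ring B and creating the C17 carbinol in A5.
- **In its favour:** it uses the same chromium chemistry as the chosen macrocyclisation, but on a six-membered ring, which is kinetically easier. The allylic C17 hydroxyl appears directly.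
- **Against it here:** A6 needs an eleven-membered ring that already holds a geometrically defined tetrasubstituted enol triflate. C15 and C16 must be set without a ring to relay from. The C17 configuration rests on a cyclic transition state of uncertain bias.
- **Comparison:** both plans create one carbinol stereocentre in the chromium step (equal). Alternative 3 is better on ring size. The chosen plan is better on access to C15 and on the order in which difficulty is met.

Key step: step 2

**Remarks before the steps.**
- Skeletal carbons are numbered C1–C17 along the target chain, with acetyl and methyl carbons skipped. α denotes the face carrying the C15 methyl and β the opposite face.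
- Compound 5 as (7aS) has C15 in the spatial sense of the target; the descriptor becomes 15R later only because CIP priorities change. No structure needs correcting.
- In Alternative 1 the trapped enolate has its oxygen on C3 and its nucleophilic carbon at C2, so A1 is a C3 silyl enol ether.
- Assumption: (R)-β-citronellene of high enantiomeric purity is commercially available.
- (S)-Phenylalanine is used in place of (S)-proline in the key step, because a primary amine forms the trisubstituted enamine of an ethyl ketone more readily. (S)-Proline is kept for the fallback.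

## Route

Step 1
Reactants: 1 2-methylcyclopentane-1,3-dione; 2 ethyl vinyl ketone
Product: 3 2-methyl-2-(3-oxopentyl)cyclopentane-1,3-dione
Conditions: H2O, AcOH (cat.), 70 °C
Reagents that add atoms: none
Why: Michael addition of the acidic dione (C15) to the enone β-carbon (C16) in water should stop cleanly at C-monoalkylation; C15 becomes quaternary but remains prochiral.

Step 2
Reactants: 3 2-methyl-2-(3-oxopentyl)cyclopentane-1,3-dione
Product: 5 (7aS)-4,7a-dimethyl-2,3,7,7a-tetrahydro-1H-indene-1,5(6H)-dione, via ketol 4 (not isolated)
Conditions: (S)-phenylalanine (1.0 equiv), HClO4 (1 M aq, 0.5 equiv), MeCN, reflux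
Reagents that add atoms: none
Why: The amino acid condenses with the side-chain ketone C9 to give the enamine C9=C10, whose carbon C10 adds to ring carbonyl C11 through a chair-like transition state in which the carboxylic acid hydrogen-bonds to that carbonyl; the closest known reaction is the Hajos–Parrish–Eder–Sauer–Wiechert cyclisation of the methyl ketone homologue. Ring B closes in the 6-(enolendo)-exo-trig mode. Hydrolysis of the iminium gives cis-fused ketol 4, which loses water under the acidic conditions to give the C10=C11 enone. The only stereocentre that survives is quaternary C15, and its configuration is decided by which of the two enantiotopic carbonyls (C11 or C14) is attacked, which the (S) configuration of the catalyst controls. The step needs enantiotopic-group selectivity only, because 3 is mirror-symmetric and an enamine toward C17 could close only a four-membered ring. A primary amino acid is chosen because the ethyl ketone should form the required trisubstituted enamine more readily with it than with a secondary amine.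

Step 3
Reactants: 5 (7aS)-4,7a-dimethyl-2,3,7,7a-tetrahydro-1H-indene-1,5(6H)-dione
Product: 6 (1S,7aS)-1-hydroxy-4,7a-dimethyl-1,2,3,6,7,7a-hexahydro-5H-inden-5-one (C14 α-OH)
Conditions: NaBH4 (0.3 equiv), EtOH, −20 °C
Reagents that add atoms: none
Why: Borohydride should reduce the saturated cyclopentanone faster than the conjugated C9 ketone, with hydride entering anti to the angular methyl; the C14 configuration is of no lasting importance because C14 is re-oxidised in step 14.

Step 4
Reactants: 6 (1S,7aS)-1-hydroxy-4,7a-dimethyl-1,2,3,6,7,7a-hexahydro-5H-inden-5-one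
Product: 7 C14 triethylsilyl ether of 6
Conditions: Et3SiCl, imidazole, DMF, 0 °C → rt
Reagents that add atoms: chlorotriethylsilane, CC[Si](Cl)(CC)CC
Why: Standard silylation; triethylsilyl is chosen because it should survive the enolate chemistry ahead and later be cleavable in the presence of tert-butyldimethylsilyl ethers.

Step 5
Reactants: 7 C14 triethylsilyl ether of 6
Product: 9 cross-conjugated dienone (C16=C17 and C10=C11; C14 α-OTES), via lithium dienolate 8 (not isolated)
Conditions: LDA, THF, −78 °C; then N-tert-butylbenzenesulfinimidoyl chloride, −78 °C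
Reagents that add atoms: none
Why: Kinetic deprotonation of the enone occurs at the α′ carbon C17; sulfur attack on the sulfinimidoyl chloride followed by syn-elimination of the sulfenamide (Mukaiyama dehydrogenation) should give the C16=C17 enone in one flask.

Step 6
Reactants: 9 cross-conjugated dienone
Product: 11 C16 β-hydroxy enone (C10=C11 retained; C14 α-OTES), via boronate 10 (not isolated)
Conditions: B2pin2, CuCl (5 mol%), NaOtBu (10 mol%), DPEphos (5 mol%), MeOH (2 equiv), THF, rt; then NaBO3·4H2O, THF/H2O, rt
Reagents that add atoms: sodium perborate, [Na+].[Na+].O[B-]1(O)OO[B-](O)(O)OO1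
Why: Copper-catalysed conjugate borylation should take the unhindered disubstituted β-carbon C16 and leave fully substituted C11 alone, adding anti to the axial C15 methyl as cuprates do on such dienones; perborate oxidation proceeds with retention and sets C16 (β-OH).

Step 7
Reactants: 11 C16 β-hydroxy enone
Product: 12 C16 β-OTBS enone
Conditions: TBSOTf, 2,6-lutidine, CH2Cl2, −78 → 0 °C
Reagents that add atoms: tert-butyldimethylsilyl triflate, CC(C)(C)[Si](C)(C)OS(=O)(=O)C(F)(F)F
Why: Silylation under non-nucleophilic base protects the β-hydroxy ketone before it can dehydrate back to the dienone.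

Step 8
Reactants: 12 C16 β-OTBS enone
Product: 13 cis-hydrindan-9-one (C11 α-H; C10 β-Me; C16 β-OTBS; C14 α-OTES)
Conditions: H2 (3 atm), 10% Pd/C, EtOAc, rt
Reagents that add atoms: none
Why: Heterogeneous hydrogenation of hydrindenones of this class gives the cis ring fusion, and the C16 silyloxy group further screens the β face of C11, so syn addition from the α face should set C11 (α-H); the C10 centre formed here is erased in step 11.

Step 9
Reactants: 13 cis-hydrindan-9-one
Product: 15 C17 α-hydroxy ketone, via potassium enolate 14 (not isolated)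
Conditions: KHMDS, THF, −78 °C; then 2-(phenylsulfonyl)-3-phenyloxaziridine, −78 °C; NH4Cl (aq)
Reagents that add atoms: 2-(phenylsulfonyl)-3-phenyloxaziridine, O=S(=O)(c1ccccc1)N1OC1c1ccccc1
Why: Kinetic deprotonation takes the C17 methylene and not the C10 methine; the Davis oxaziridine should then hydroxylate the enolate anti to the adjacent C16 silyloxy group, giving the trans (C17 α) carbinol.

Step 10
Reactants: 15 C17 α-hydroxy ketone
Product: 16 C16 β/C17 α bis-OTBS ketone
Conditions: TBSOTf, 2,6-lutidine, CH2Cl2, 0 °C
Reagents that add atoms: tert-butyldimethylsilyl triflate, CC(C)(C)[Si](C)(C)OS(=O)(=O)C(F)(F)F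
Why: Silylation of the α-hydroxy ketone under mild base avoids α-ketol isomerisation and blocks the C17 oxygen for the next enolisation.

Step 11
Reactants: 16 bis-OTBS ketone
Product: 18 C9 enol triflate (C9=C10), via potassium enolate 17 (not isolated)
Conditions: KHMDS, THF, −78 °C; then Comins' reagent, −78 → −40 °C
Reagents that add atoms: N-(5-chloropyridin-2-yl)bis(trifluoromethanesulfonyl)imide, Clc1ccc(nc1)N(S(=O)(=O)C(F)(F)F)S(=O)(=O)C(F)(F)F
Why: The C17 hydrogen is flanked by two bulky silyloxy groups and an α-oxygen disfavours enolate formation on that side, so the base should remove the C10 hydrogen; O-sulfonylation of the enolate fixes the C9=C10 alkene and erases the C10 stereocentre.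

Step 12
Reactants: 18 C9 enol triflate; 19 (R)-β-citronellene [(3R)-3,7-dimethylocta-1,6-diene]
Product: 21 core carrying the (3R)-3,7-dimethyloct-6-enyl chain at C9 (C14 α-OTES; C16 and C17 OTBS), via alkylborane 20 (not isolated)
Conditions: 19, 9-BBN, THF, 0 °C → rt; then 18, Pd(dppf)Cl2 (5 mol%), AsPh3, Cs2CO3, DMF/H2O, 50 °C
Reagents that add atoms: none
Why: 9-BBN hydroborates only the monosubstituted alkene of 19, at its terminal carbon; B-alkyl Suzuki–Miyaura coupling (zerovalent palladium inserting into the C9–O triflate bond) should form C8–C9, and the C6 stereocentre comes unchanged from the chiral pool.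

Step 13
Reactants: 21 C9-alkylated core
Product: 22 C14 α-alcohol (C16 and C17 OTBS retained)
Conditions: PPTS (cat.), MeOH/CH2Cl2, rt
Reagents that add atoms: none
Why: Mild acidic methanolysis should cleave the triethylsilyl ether much faster than the two secondary tert-butyldimethylsilyl ethers.

Step 14
Reactants: 22 C14 α-alcohol
Product: 24 C12=C13 enone (C14 ketone), via ketone 23 (not isolated)
Conditions: IBX (3.5 equiv), DMSO/fluorobenzene, 75 °C
Reagents that add atoms: none
Why: IBX oxidises the alcohol to the ketone and then dehydrogenates it through its only possible enol (toward C13, since C15 is quaternary), so the cyclopentenone should form regiospecifically in one flask.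

Step 15
Reactants: 24 C12=C13 enone
Product: 26 C12 α-vinyl C14 ketone, via silyl enol ether 25 (not isolated)
Conditions: CH2=CHMgBr, CuBr·SMe2 (0.3 equiv), Me3SiCl, THF, −78 °C; then 1 M HCl (aq), 0 °C
Reagents that add atoms: vinylmagnesium bromide, C=C[Mg]Br
Why: Copper-catalysed, silyl-chloride-accelerated conjugate addition should deliver the vinyl group to C12 trans to the C10 substituent on neighbouring C11 (the convex face of the cis-hydrindane), as is usual for 4-substituted cyclopentenones; this sets C12.

Step 16
Reactants: 26 C12 α-vinyl C14 ketone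
Product: 27 C14 tosylhydrazone
Conditions: TsNHNH2, AcOH (cat.), EtOH, 70 °C
Reagents that add atoms: p-toluenesulfonyl hydrazide, Cc1ccc(cc1)S(=O)(=O)NN
Why: Condensation of the only carbonyl group; silyl ethers and the three alkenes are inert to the weakly acidic conditions.

Step 17
Reactants: 27 C14 tosylhydrazone
Product: 29 C12 α-vinyl hydrindene with C14 as methylene, via N-borylhydrazine 28 (not isolated)
Conditions: catecholborane, CHCl3, 0 °C; then NaOAc·3H2O, 60 °C
Reagents that add atoms: none
Why: Hydroboration of the C=N bond and acetate-induced loss of sulfinate give a diazene that extrudes N2 (tosylhydrazone reduction); the conditions are neither strongly basic nor acidic, so the silyl ethers and the C12 centre should be untouched.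

Step 18
Reactants: 29 C14-deoxygenated vinyl compound
Product: 30 C12 α-acetyl compound (methyl ketone at C2)
Conditions: PdCl2 (10 mol%), CuCl, O2 (1 atm), DMF/H2O 7:1, rt
Reagents that add atoms: water, O
Why: Tsuji–Wacker oxidation is selective for monosubstituted alkenes and should leave the trisubstituted and tetrasubstituted alkenes alone; Markovnikov hydroxypalladation places the carbonyl on C2.

Step 19
Reactants: 30 C12 α-acetyl compound
Product: 32 C2 enol triflate (C1=C2), via potassium enolate 31 (not isolated)
Conditions: KHMDS, THF, −78 °C; then Comins' reagent, −78 °C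
Reagents that add atoms: N-(5-chloropyridin-2-yl)bis(trifluoromethanesulfonyl)imide, Clc1ccc(nc1)N(S(=O)(=O)C(F)(F)F)S(=O)(=O)C(F)(F)F
Why: Kinetic deprotonation of a methyl ketone takes the methyl group and not the C12 methine, so the terminal enol triflate should form without epimerising C12.

Step 20
Reactants: 32 C2 enol triflate
Product: 34 C3 aldehyde, via diol 33 (not isolated)
Conditions: OsO4 (2 mol%), NaIO4, 2,6-lutidine, dioxane/H2O, rt
Reagents that add atoms: osmium tetroxide, O=[Os](=O)(=O)=O; sodium periodate, [Na+].[O-]I(=O)(=O)=O
Why: Lemieux–Johnson cleavage: OsO4 should dihydroxylate the accessible, electron-rich trisubstituted alkene in preference to the shielded tetrasubstituted C9=C10 and the electron-poor enol triflate, and periodate cleaves the diol to the C3 aldehyde and acetone.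

Step 21
Reactants: 34 C3 aldehyde
Product: 35 tricyclic (3R)-allylic alcohol (C16 and C17 OTBS)
Conditions: CrCl2 (10 equiv), NiCl2 (cat.), degassed DMSO/THF, rt, slow addition to high dilution
Reagents that add atoms: none
Why: Nozaki–Hiyama–Kishi reaction: nickel-mediated activation of the C2 triflate and transfer to chromium give an alkenylchromium species that adds to the C3 aldehyde, forming C2–C3 and closing ring C (11-exo-trig); C3 is set by the conformation of the forming ring held on the rigid A/B core, and the 3R carbinol is the one required.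

Step 22
Reactants: 35 tricyclic (3R)-allylic alcohol
Product: 36 C3 acetate (C16 and C17 OTBS)
Conditions: Ac2O, DMAP (cat.), pyridine, CH2Cl2, rt
Reagents that add atoms: acetic anhydride, CC(=O)OC(C)=O
Why: Acylation of the only free hydroxyl group under standard nucleophilic catalysis.

Step 23
Reactants: 36 C3 acetate
Product: 37 target CNP0192310.2
Conditions: HF·pyridine, pyridine, THF, 0 °C → rt
Reagents that add atoms: none
Why: Buffered fluoride should cleave both Si–O bonds while leaving the allylic acetate and the alkenes intact.

## Compound list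

1 | 2-methylcyclopentane-1,3-dione | CC1C(=O)CCC1=O | starting material
2 | ethyl vinyl ketone (pent-1-en-3-one) | CCC(=O)C=C | starting material
3 | 2-methyl-2-(3-oxopentyl)cyclopentane-1,3-dione | CCC(=O)CCC1(C)C(=O)CCC1=O | intermediate
4 | (3aS,7aS)-3a-hydroxy-4,7a-dimethylhexahydro-1H-indene-1,5(4H)-dione (cis-fused ketol, C10 epimers) | CC1C(=O)CC[C@]2(C)C(=O)CC[C@]12O | intermediate (not isolated)
5 | (7aS)-4,7a-dimethyl-2,3,7,7a-tetrahydro-1H-indene-1,5(6H)-dione | CC1=C2CCC(=O)[C@@]2(C)CCC1=O | intermediate
6 | (1S,7aS)-1-hydroxy-4,7a-dimethyl-1,2,3,6,7,7a-hexahydro-5H-inden-5-one | CC1=C2CC[C@H](O)[C@@]2(C)CCC1=O | intermediate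
7 | (1S,7aS)-4,7a-dimethyl-1-(triethylsilyloxy)-1,2,3,6,7,7a-hexahydro-5H-inden-5-one | CC1=C2CC[C@H](O[Si](CC)(CC)CC)[C@@]2(C)CCC1=O | intermediate
8 | lithium cross-conjugated dienolate of 7 (C9–OLi, C9=C17, C10=C11) | [Li+].CC1=C2CC[C@H](O[Si](CC)(CC)CC)[C@@]2(C)CC=C1[O-] | intermediate (not isolated)
9 | (1S,7aS)-4,7a-dimethyl-1-(triethylsilyloxy)-1,2,3,7a-tetrahydro-5H-inden-5-one (C16=C17, C10=C11) | CC1=C2CC[C@H](O[Si](CC)(CC)CC)[C@@]2(C)C=CC1=O | intermediate
10 | C16 β-(pinacolboryl) enone | CC1=C2CC[C@H](O[Si](CC)(CC)CC)[C@@]2(C)[C@@H](B3OC(C)(C)C(C)(C)O3)CC1=O | intermediate (not isolated)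
11 | C16 β-hydroxy enone (C14 α-OTES) | CC1=C2CC[C@H](O[Si](CC)(CC)CC)[C@@]2(C)[C@@H](O)CC1=O | intermediate
12 | C16 β-OTBS enone (C14 α-OTES) | CC1=C2CC[C@H](O[Si](CC)(CC)CC)[C@@]2(C)[C@@H](O[Si](C)(C)C(C)(C)C)CC1=O | intermediate
13 | cis-hydrindan-9-one (C11 α-H, C10 β-Me, C16 β-OTBS, C14 α-OTES) | C[C@H]1[C@H]2CC[C@H](O[Si](CC)(CC)CC)[C@@]2(C)[C@@H](O[Si](C)(C)C(C)(C)C)CC1=O | intermediate
14 | potassium enolate of 13 (C9=C17) | [K+].C[C@H]1[C@H]2CC[C@H](O[Si](CC)(CC)CC)[C@@]2(C)[C@@H](O[Si](C)(C)C(C)(C)C)C=C1[O-] | intermediate (not isolated)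
15 | C17 α-hydroxy ketone (C16 β-OTBS, C14 α-OTES) | C[C@H]1[C@H]2CC[C@H](O[Si](CC)(CC)CC)[C@@]2(C)[C@@H](O[Si](C)(C)C(C)(C)C)[C@H](O)C1=O | intermediate
16 | C16 β/C17 α bis-OTBS ketone (C14 α-OTES) | C[C@H]1[C@H]2CC[C@H](O[Si](CC)(CC)CC)[C@@]2(C)[C@@H](O[Si](C)(C)C(C)(C)C)[C@H](O[Si](C)(C)C(C)(C)C)C1=O | intermediate
17 | potassium enolate of 16 (C9=C10) | [K+].[O-]C1=C(C)[C@H]2CC[C@H](O[Si](CC)(CC)CC)[C@@]2(C)[C@@H](O[Si](C)(C)C(C)(C)C)[C@@H]1O[Si](C)(C)C(C)(C)C | intermediate (not isolated)
18 | C9 enol triflate (C9=C10; C14 α-OTES; C16 β- and C17 α-OTBS) | FC(F)(F)S(=O)(=O)OC1=C(C)[C@H]2CC[C@H](O[Si](CC)(CC)CC)[C@@]2(C)[C@@H](O[Si](C)(C)C(C)(C)C)[C@@H]1O[Si](C)(C)C(C)(C)C | intermediate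
19 | (R)-β-citronellene, (3R)-3,7-dimethylocta-1,6-diene | C=C[C@H](C)CCC=C(C)C | starting material
20 | B-[(3S)-3,7-dimethyloct-6-en-1-yl]-9-borabicyclo[3.3.1]nonane | CC(C)=CCC[C@@H](C)CCB1C2CCCC1CCC2 | intermediate (not isolated)
21 | C9-alkylated core (C8–C9 joined; C14 α-OTES; C16, C17 OTBS) | CC(C)=CCC[C@@H](C)CCC1=C(C)[C@H]2CC[C@H](O[Si](CC)(CC)CC)[C@@]2(C)[C@@H](O[Si](C)(C)C(C)(C)C)[C@@H]1O[Si](C)(C)C(C)(C)C | intermediate
22 | C14 α-alcohol | CC(C)=CCC[C@@H](C)CCC1=C(C)[C@H]2CC[C@H](O)[C@@]2(C)[C@@H](O[Si](C)(C)C(C)(C)C)[C@@H]1O[Si](C)(C)C(C)(C)C | intermediate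
23 | C14 ketone | CC(C)=CCC[C@@H](C)CCC1=C(C)[C@H]2CCC(=O)[C@@]2(C)[C@@H](O[Si](C)(C)C(C)(C)C)[C@@H]1O[Si](C)(C)C(C)(C)C | intermediate (not isolated)
24 | C12=C13 enone (C14 ketone) | CC(C)=CCC[C@@H](C)CCC1=C(C)[C@H]2C=CC(=O)[C@@]2(C)[C@@H](O[Si](C)(C)C(C)(C)C)[C@@H]1O[Si](C)(C)C(C)(C)C | intermediate
25 | C14 trimethylsilyl enol ether with C12 α-vinyl | CC(C)=CCC[C@@H](C)CCC1=C(C)[C@H]2[C@H](C=C)C=C(O[Si](C)(C)C)[C@@]2(C)[C@@H](O[Si](C)(C)C(C)(C)C)[C@@H]1O[Si](C)(C)C(C)(C)C | intermediate (not isolated)
26 | C12 α-vinyl C14 ketone | CC(C)=CCC[C@@H](C)CCC1=C(C)[C@H]2[C@H](C=C)CC(=O)[C@@]2(C)[C@@H](O[Si](C)(C)C(C)(C)C)[C@@H]1O[Si](C)(C)C(C)(C)C | intermediate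
27 | C14 tosylhydrazone | CC(C)=CCC[C@@H](C)CCC1=C(C)[C@H]2[C@H](C=C)CC(=NNS(=O)(=O)c3ccc(C)cc3)[C@@]2(C)[C@@H](O[Si](C)(C)C(C)(C)C)[C@@H]1O[Si](C)(C)C(C)(C)C | intermediate
28 | C14 N-(catecholboryl)-N′-tosylhydrazine | CC(C)=CCC[C@@H](C)CCC1=C(C)[C@H]2[C@H](C=C)CC(N(NS(=O)(=O)c3ccc(C)cc3)B3Oc4ccccc4O3)[C@@]2(C)[C@@H](O[Si](C)(C)C(C)(C)C)[C@@H]1O[Si](C)(C)C(C)(C)C | intermediate (not isolated)
29 | C12 α-vinyl compound with C14 methylene | CC(C)=CCC[C@@H](C)CCC1=C(C)[C@H]2[C@H](C=C)CC[C@@]2(C)[C@@H](O[Si](C)(C)C(C)(C)C)[C@@H]1O[Si](C)(C)C(C)(C)C | intermediate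
30 | C12 α-acetyl compound | CC(C)=CCC[C@@H](C)CCC1=C(C)[C@H]2[C@H](C(C)=O)CC[C@@]2(C)[C@@H](O[Si](C)(C)C(C)(C)C)[C@@H]1O[Si](C)(C)C(C)(C)C | intermediate
31 | potassium enolate of 30 (C1=C2) | [K+].CC(C)=CCC[C@@H](C)CCC1=C(C)[C@H]2[C@H](C(=C)[O-])CC[C@@]2(C)[C@@H](O[Si](C)(C)C(C)(C)C)[C@@H]1O[Si](C)(C)C(C)(C)C | intermediate (not isolated)
32 | C2 enol triflate (C1=C2) | CC(C)=CCC[C@@H](C)CCC1=C(C)[C@H]2[C@H](C(=C)OS(=O)(=O)C(F)(F)F)CC[C@@]2(C)[C@@H](O[Si](C)(C)C(C)(C)C)[C@@H]1O[Si](C)(C)C(C)(C)C | intermediate
33 | chain-terminal vicinal diol (carbinol centre unassigned) | CC(C)(O)C(O)CC[C@@H](C)CCC1=C(C)[C@H]2[C@H](C(=C)OS(=O)(=O)C(F)(F)F)CC[C@@]2(C)[C@@H](O[Si](C)(C)C(C)(C)C)[C@@H]1O[Si](C)(C)C(C)(C)C | intermediate (not isolated)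
34 | C3 aldehyde with C2 enol triflate | O=CCC[C@@H](C)CCC1=C(C)[C@H]2[C@H](C(=C)OS(=O)(=O)C(F)(F)F)CC[C@@]2(C)[C@@H](O[Si](C)(C)C(C)(C)C)[C@@H]1O[Si](C)(C)C(C)(C)C | intermediate
35 | tricyclic (3R)-allylic alcohol (C16 β- and C17 α-OTBS) | C=C1[C@H](O)CC[C@@H](C)CCC2=C(C)[C@H]3[C@H]1CC[C@@]3(C)[C@@H](O[Si](C)(C)C(C)(C)C)[C@@H]2O[Si](C)(C)C(C)(C)C | intermediate
36 | C3 acetate (C16 β- and C17 α-OTBS) | C=C1[C@H](OC(C)=O)CC[C@@H](C)CCC2=C(C)[C@H]3[C@H]1CC[C@@]3(C)[C@@H](O[Si](C)(C)C(C)(C)C)[C@@H]2O[Si](C)(C)C(C)(C)C | intermediate
37 | CNP0192310.2, (3R,6S,11R,12R,15R,16R,17R)-3-acetoxy-16,17-diol (skeletal numbering) | C=C1[C@H](OC(C)=O)CC[C@@H](C)CCC2=C(C)[C@H]3[C@H]1CC[C@@]3(C)[C@@H](O)[C@@H]2O | target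

## Step count and least certain steps

Total: 23 steps. Longest linear sequence: 23 steps (1 and 2 to 37); 19 is bought and enters in step 12.

**Step 2 (key step).** Most likely problem: incomplete discrimination between the enantiotopic carbonyls C11 and C14, because enamine formation from the ethyl ketone is slow and an acid-only, non-selective aldol can compete at reflux. Fallback: separate bond formation from dehydration. Setting out from 3, (S)-proline (catalytic, DMF, rt) gives ketol 4, which is isolated and recrystallised to raise its enantiomeric purity. Dehydration with TsOH in hot toluene then returns to the route at 5. This fallback makes no compound outside the list (entry F0).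

**Step 8.** Most likely problem: delivery of hydrogen to the β face of C11, giving the trans ring fusion, if binding of the catalyst anti to the angular methyl outweighs the usual cis preference. Fallback: let a hydroxyl group direct the reduction. Setting out from 12, α′-hydroxylation (KHMDS, then the Davis oxaziridine) gives the α′-hydroxy enone F1. Its C17 α-hydroxyl then directs homogeneous hydrogenation with [Ir(cod)(PCy3)(py)]PF6 (H2, CH2Cl2) to the α face. This returns to the route at 15.

**Step 9.** Most likely problem: β-elimination of the C16 silyloxy group from the C17 enolate, regenerating a C16=C17 enone before oxygen transfer. Fallback: carry the C16 oxygen as an alkoxide, which cannot leave. Setting out from 11, hydrogenation (H2, Pd/C, EtOAc) gives the saturated hydroxy ketone F2. Double deprotonation (LDA, 2.2 equiv) and Davis oxidation, anti to the alkoxide, give the trans-diol ketone F3. Bis-silylation (TBSOTf, 2,6-lutidine) returns to the route at 16.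

**Step 11.** Most likely problem: deprotonation at C17 in place of C10, followed by loss of the C16 silyloxy group, because both α-positions are methines. Fallback: fix the enolate position by conjugate reduction. Setting out from 11, dianion hydroxylation at the enone stage (LDA 2.2 equiv, Davis oxaziridine) gives the diol enone F4, and TBSOTf gives the bis-silyl enone F5. 1,4-Hydrosilylation with Et3SiH and catalytic RhCl(PPh3)3 gives the triethylsilyl enol ether F6, in which the double bond can only be C9=C10. CsF with PhNTf2 converts F6 into the triflate and returns to the route at 18.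

**Step 16 (with step 17).** Most likely problem: slow or incomplete condensation at the neopentyl C14 ketone, or partial alkene formation during the reduction. Fallback: radical deoxygenation. Setting out from 26, NaBH4 gives the C14 alcohol F7. NaH, CS2 and MeI give the S-methyl xanthate F8. Bu3SnH with AIBN in hot toluene (Barton–McCombie) returns to the route at 29.

**Step 21.** Most likely problem: intermolecular coupling in place of closure of the strained eleven-membered ring, and poor facial selectivity at the aldehyde, since only the ring conformation controls C3. Fallback for the stereochemical part: reset C3 under reagent control. Setting out from 34, the carbinol mixture from the chromium reaction (35 together with its C3 epimer F9) is oxidised with Dess–Martin periodinane to the macrocyclic enone F10. Corey–Bakshi–Shibata reduction ((S)-Me-oxazaborolidine, catecholborane, −78 °C), with the alkenyl side as the larger group, returns to the route at 35.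

## Further compounds

F0 | step 2 | none | none
F1 | step 8 | C17 α-hydroxy enone (C16 β-OTBS, C14 α-OTES, C10=C11) | CC1=C2CC[C@H](O[Si](CC)(CC)CC)[C@@]2(C)[C@@H](O[Si](C)(C)C(C)(C)C)[C@H](O)C1=O
F2 | step 9 | C16 β-hydroxy cis-hydrindan-9-one (C14 α-OTES) | C[C@H]1[C@H]2CC[C@H](O[Si](CC)(CC)CC)[C@@]2(C)[C@@H](O)CC1=O
F3 | step 9 | C16 β,C17 α-dihydroxy cis-hydrindan-9-one (C14 α-OTES) | C[C@H]1[C@H]2CC[C@H](O[Si](CC)(CC)CC)[C@@]2(C)[C@@H](O)[C@H](O)C1=O
F4 | step 11 | C16 β,C17 α-dihydroxy enone (C14 α-OTES) | CC1=C2CC[C@H](O[Si](CC)(CC)CC)[C@@]2(C)[C@@H](O)[C@H](O)C1=O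
F5 | step 11 | C16 β,C17 α-bis-OTBS enone (C14 α-OTES) | CC1=C2CC[C@H](O[Si](CC)(CC)CC)[C@@]2(C)[C@@H](O[Si](C)(C)C(C)(C)C)[C@H](O[Si](C)(C)C(C)(C)C)C1=O
F6 | step 11 | C9 triethylsilyl enol ether (C9=C10, C11 α-H) | CC[Si](CC)(CC)OC1=C(C)[C@H]2CC[C@H](O[Si](CC)(CC)CC)[C@@]2(C)[C@@H](O[Si](C)(C)C(C)(C)C)[C@@H]1O[Si](C)(C)C(C)(C)C
F7 | step 16 | C14 alcohol of 26 (C14 configuration unassigned) | CC(C)=CCC[C@@H](C)CCC1=C(C)[C@H]2[C@H](C=C)CC(O)[C@@]2(C)[C@@H](O[Si](C)(C)C(C)(C)C)[C@@H]1O[Si](C)(C)C(C)(C)C
F8 | step 16 | C14 S-methyl xanthate (C14 configuration unassigned) | CC(C)=CCC[C@@H](C)CCC1=C(C)[C@H]2[C@H](C=C)CC(OC(=S)SC)[C@@]2(C)[C@@H](O[Si](C)(C)C(C)(C)C)[C@@H]1O[Si](C)(C)C(C)(C)C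
F9 | step 21 | (3S)-epimer of 35 | C=C1[C@@H](O)CC[C@@H](C)CCC2=C(C)[C@H]3[C@H]1CC[C@@]3(C)[C@@H](O[Si](C)(C)C(C)(C)C)[C@@H]2O[Si](C)(C)C(C)(C)C
F10 | step 21 | macrocyclic C3 enone (C1=C2–C3=O) | C=C1C(=O)CC[C@@H](C)CCC2=C(C)[C@H]3[C@H]1CC[C@@]3(C)[C@@H](O[Si](C)(C)C(C)(C)C)[C@@H]2O[Si](C)(C)C(C)(C)C
A1 | alternative 1 | ring B/ring C bicycle as C3 trimethylsilyl enol ether (vinyl groups on C12 and C15) | C=C[C@H]1/C=C(\O[Si](C)(C)C)CC[C@@H](C)CCC2=C(C)[C@@H]1[C@@](C)(C=C)[C@@H](O[Si](C)(C)C(C)(C)C)[C@@H]2O[Si](C)(C)C(C)(C)C
A2 | alternative 1 | spiro cycloheptanol with (Z)-buta-1,3-dienyl group on C3, drawn with the C3 and C9 configuration a chair-like transition state requires | C=C/C=C\[C@]1(O)CC[C@@H](C)CC[C@@]12C(C)=C[C@@](C)(C=C)[C@@H](O[Si](C)(C)C(C)(C)C)[C@@H]2O[Si](C)(C)C(C)(C)C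
A3 | alternative 2 | C16/C17 acetonide of the target | C=C1[C@H](OC(C)=O)CC[C@@H](C)CCC2=C(C)[C@H]3[C@H]1CC[C@@]3(C)[C@H]4OC(C)(C)O[C@H]24
A4 | alternative 2 | thirteen-membered-ring precursor with C9 methylene and C11 isopropenyl | C=C1[C@H](OC(C)=O)CC[C@@H](C)CCC(=C)[C@H]2OC(C)(C)O[C@@H]2[C@]3(C)CC[C@@H]1[C@@H]3C(C)=C
A5 | alternative 3 | C16 triethylsilyl ether of the target | C=C1[C@H](OC(C)=O)CC[C@@H](C)CCC2=C(C)[C@H]3[C@H]1CC[C@@]3(C)[C@@H](O[Si](CC)(CC)CC)[C@@H]2O
A6 | alternative 3 | A/C bicycle with C9 enol triflate and C17 aldehyde | C=C1[C@H](OC(C)=O)CC[C@@H](C)CC/C(OS(=O)(=O)C(F)(F)F)=C(\C)[C@H]2[C@H]1CC[C@@]2(C)[C@@H](O[Si](CC)(CC)CC)C=O
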